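**Strategy.** Ring A is cut at its two opposite bonds C2–C3 and C5–C10; C5–C10 is also the fusion bond of ring B, so both rings open to one acyclic chain. In the key step the potassium trienolate of the acyclic skipped dienone ester sulfoxide 9 closes ring B through C5–C10 (isophorone-type disrotatory 6π closure; the 3E,7Z geometry makes C5–H and C10–CH3 trans), and the sulfinyl carbanion at C2 then acylates the non-enolisable C3 ester beside the gem-dimethyl carbon C4, closing ring A through C2–C3. The C8 oxygen, the C3 carbonyl and the quaternary C4 and C10 of the target are what the step exploits; the sulfinyl group is a traceless chiral handle.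

Key step: step 6

Remark: labdane numbering (C1–C20) of the target is used for every intermediate; 1, 3 and 13 are taken as commercial.
Remark: C2 of 12 and 19 is a labile β-keto sulfoxide centre and is left unspecified; the two C10 epimers of 12 are diastereomers because of the sulfinyl group, and only the (5S,10R) one is carried on after chromatography.

Step 1
Reactants: 1 (R)-methyl p-tolyl sulfoxide
Product: 2 (R)-but-3-yn-1-yl p-tolyl sulfoxide
Conditions: LiN(i-Pr)2 (2.1 equiv), THF, −78 °C; HC≡CCH2Br; aq NH4Cl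
Reagents that add atoms: propargyl bromide, C#CCBr
Why: Alkylation of the α-sulfinyl carbanion with the propargylic halide extends the methyl group and leaves the sulfur stereocentre untouched.

Step 2
Reactants: 3 methyl 2,2-dimethylpent-4-enoate
Product: 4 methyl 2,2-dimethyl-4-oxobutanoate
Conditions: O3, CH2Cl2, −78 °C; Me2S
Reagents that add atoms: ozone, [O-][O+]=O
Why: Ozonolysis with reductive work-up cleaves the only alkene to the aldehyde and the neopentyl ester is inert.

Step 3
Reactants: 4 methyl 2,2-dimethyl-4-oxobutanoate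
Product: 5 (E)-6-methoxy-5,5-dimethyl-6-oxohex-3-enoic acid
Conditions: CH2(CO2H)2, Et3N, 90 °C
Reagents that add atoms: malonic acid, OC(=O)CC(=O)O
Why: Knoevenagel–Doebner condensation under amine (Ragoussis) conditions isomerises the alkylidene malonic acid before decarboxylation and so gives the (E)-β,γ-unsaturated acid, which fixes the C5=C6 geometry.

Step 4
Reactants: 5 (E)-6-methoxy-5,5-dimethyl-6-oxohex-3-enoic acid; 2 (R)-but-3-yn-1-yl p-tolyl sulfoxide
Product: 8 methyl (E)-2,2-dimethyl-6-oxo-10-[(R)-p-tolylsulfinyl]dec-3-en-7-ynoate, via acid chloride 6 (not isolated), via alkynylzinc chloride 7 (not isolated)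
Conditions: 5: (COCl)2, DMF (cat.), CH2Cl2, 0 °C, then evaporation; 2: LiN(i-Pr)2 (1.0 equiv), THF, −78 °C, then ZnCl2; Pd(PPh3)4 (5 mol %), THF, 0 °C to rt
Reagents that add atoms: none
Why: Negishi acylation couples the non-basic alkynylzinc with the acid chloride under Pd(PPh3)4 catalysis without enolising the doubly activated C7 methylene.

Step 5
Reactants: 8 methyl (E)-2,2-dimethyl-6-oxo-10-[(R)-p-tolylsulfinyl]dec-3-en-7-ynoate
Product: 9 methyl (3E,7Z)-2,2,8-trimethyl-6-oxo-10-[(R)-p-tolylsulfinyl]deca-3,7-dienoate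
Conditions: Me2CuLi, THF, −78 °C; AcOH, −78 °C
Reagents that add atoms: lithium dimethylcuprate, [Li+].C[Cu-]C
Why: Syn carbocupration of the ynone followed by protonation with retention at low temperature should place the C1 arm cis to the C8 carbonyl, i.e. the (7Z)-β-methyl enone.

Step 6
Reactants: 9 methyl (3E,7Z)-2,2,8-trimethyl-6-oxo-10-[(R)-p-tolylsulfinyl]deca-3,7-dienoate
Product: 12 (4aS,8aR)-5,5,8a-trimethyl-7-[(R)-p-tolylsulfinyl]-4a,5,8,8a-tetrahydronaphthalene-2,6(1H,7H)-dione, via potassium trienolate 10 (not isolated), via potassium cyclohexadienolate 11 (not isolated)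
Conditions: KN(SiMe3)2 (1.1 equiv), THF, −78 to 50 °C; then LiN(i-Pr)2 (2.3 equiv), −78 to 0 °C; aq NH4Cl; chromatography
Reagents that add atoms: none
Why: Proposed new method: KN(SiMe3)2 removes the doubly activated (α-keto and allylic) C7 proton to give cross-conjugated trienolate 10, whose γ-carbon C5 adds to C10 of the enone arm by disrotatory 6π closure (a 6-endo vinylogous Michael addition) to give 11, forming C5–C10 and ring B; LiN(i-Pr)2 then makes the α-sulfinyl carbanion at C2, which attacks the neopentyl ester C3 in a 6-exo-trig Claisen (Dieckmann-type) acylation, forming C2–C3 and ring A. The closest known reactions are the base-mediated cyclisation of cross-conjugated dienones (phorone to isophorone), the thermal 6π electrocyclisation of siloxyhexatrienes and the Corey–Chaykovsky/Solladié acylation of sulfinyl carbanions by esters. The relative configuration of C5 and C10 follows from orbital symmetry: the 3E terminus holds C4 outside and the 7Z terminus holds the C1 arm inside, so C5–H and C10–CH3 end up trans, and C5 stays correctable afterwards because it is the γ-position of the new enone. The absolute sense at C10 is at best weakly biased by the (R)-sulfinyl group, whose real task is to make the two C10 epimers diastereomers that are separated on silica. The step needs deprotonation at C7 and not at C1 or C20, which the skipped enone secures because only the C7 dienolate has an enone arm to attack. It also needs acylation only after ring B has formed, which is secured because C2 reaches C3 through a six-membered transition state only then.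

Step 7
Reactants: 13 (E)-3-methylpent-2-en-4-yn-1-ol
Product: 14 [(2S,3S)-3-ethynyl-3-methyloxiran-2-yl]methanol
Conditions: Ti(O-i-Pr)4 (10 mol %), L-(+)-diethyl tartrate (12 mol %), t-BuOOH, 4 Å MS, CH2Cl2, −20 °C
Reagents that add atoms: tert-butyl hydroperoxide, CC(C)(C)OO
Why: Sharpless asymmetric epoxidation with the L-(+)-tartrate delivers oxygen to the face of the (E)-allylic alcohol that gives the (2S,3S)-epoxide, which sets the future C13.

Step 8
Reactants: 14 [(2S,3S)-3-ethynyl-3-methyloxiran-2-yl]methanol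
Product: 15 (R)-3-methylpent-4-ene-1,3-diol
Conditions: NaAlH2(OCH2CH2OMe)2 (excess), THF, 0 to 45 °C; Rochelle salt
Reagents that add atoms: none
Why: Alkoxide-directed hydride delivery opens the 2,3-epoxy alcohol at C2 to the 1,3-diol and the tertiary propargylic alkoxide then directs trans-hydroalumination of the alkyne to the vinyl group, while the C13–O bond and its configuration are retained.

Step 9
Reactants: 15 (R)-3-methylpent-4-ene-1,3-diol
Product: 16 (R)-3-methyl-1,3-bis(triethylsilyloxy)pent-4-ene
Conditions: Et3SiOTf (2.3 equiv), 2,6-lutidine, CH2Cl2, −78 to 0 °C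
Reagents that add atoms: triethylsilyl trifluoromethanesulfonate, CC[Si](CC)(CC)OS(=O)(=O)C(F)(F)F
Why: The silyl triflate silylates both the primary and the hindered tertiary hydroxyl.

Step 10
Reactants: 16 (R)-3-methyl-1,3-bis(triethylsilyloxy)pent-4-ene
Product: 17 (R)-3-methyl-3-(triethylsilyloxy)pent-4-en-1-ol
Conditions: pyridinium p-toluenesulfonate (cat.), MeOH/CH2Cl2, 0 °C
Reagents that add atoms: none
Why: Mild acid methanolysis cleaves the primary triethylsilyl ether much faster than the tertiary one.

Step 11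
Reactants: 12 (4aS,8aR)-5,5,8a-trimethyl-7-[(R)-p-tolylsulfinyl]-4a,5,8,8a-tetrahydronaphthalene-2,6(1H,7H)-dione; 17 (R)-3-methyl-3-(triethylsilyloxy)pent-4-en-1-ol
Product: 19 (5S,9R,10R,13R)-2-[(R)-p-tolylsulfinyl]-13-(triethylsilyloxy)-17-norlabda-6,14-diene-3,8-dione, via primary triflate 18 (not isolated)
Conditions: 17: Tf2O, 2,6-di-tert-butylpyridine, CH2Cl2, −78 °C; 12: LiN(i-Pr)2 (2.2 equiv), THF, −78 °C; then 18, −78 to −30 °C
Reagents that add atoms: none
Why: In this dianion alkylation the β-keto sulfoxide is masked as its enolate and the kinetic cross-conjugated enolate at C9 is alkylated by the primary triflate axially, anti to the axial C10 methyl, which sets C9.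

Step 12
Reactants: 19 (5S,9R,10R,13R)-2-[(R)-p-tolylsulfinyl]-13-(triethylsilyloxy)-17-norlabda-6,14-diene-3,8-dione
Product: 20 (5S,9R,10R,13R)-13-(triethylsilyloxy)-17-norlabda-6,14-diene-3,8-dione
Conditions: aluminium amalgam (Al/Hg), THF/H2O, 0 °C to rt
Reagents that add atoms: none
Why: Aluminium amalgam cleaves the C2–S bond of the β-keto sulfoxide (Corey–Chaykovsky desulfinylation) and should leave the enone, the vinyl group and the silyl ether intact.

Step 13
Reactants: 20 (5S,9R,10R,13R)-13-(triethylsilyloxy)-17-norlabda-6,14-diene-3,8-dione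
Product: 21 (3S,5S,9R,10R,13R)-3-hydroxy-13-(triethylsilyloxy)-17-norlabd-14-en-8-one
Conditions: LiBH(s-Bu)3 (3 equiv), THF, −78 to −40 °C; aq NH4Cl
Reagents that add atoms: none
Why: The bulky borohydride adds 1,4 to the cyclohexenone (C8 is then held as its boron enolate) and reduces the hindered C3 ketone from the equatorial direction to the axial (3S) alcohol, without enolising C9.

Step 14
Reactants: 21 (3S,5S,9R,10R,13R)-3-hydroxy-13-(triethylsilyloxy)-17-norlabd-14-en-8-one
Product: 22 (3S,5S,8R,9R,10R,13R)-13-(triethylsilyloxy)labd-14-ene-3,8-diol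
Conditions: MeLi, CeCl3, THF, −78 °C
Reagents that add atoms: methyllithium, [Li]C
Why: The organocerium reagent (Imamoto) adds to the C8 ketone without enolisation and from the face opposite the 1,3-diaxial C10 methyl, which should give the axial 8-hydroxyl (8R).

Step 15
Reactants: 22 (3S,5S,8R,9R,10R,13R)-13-(triethylsilyloxy)labd-14-ene-3,8-diol
Product: 23 (3R,5S,8R,9R,10R,13R)-3-bromo-13-(triethylsilyloxy)labd-14-en-8-ol
Conditions: CBr4, PPh3, 2,6-lutidine, CH2Cl2, 0 °C to rt
Reagents that add atoms: carbon tetrabromide, BrC(Br)(Br)Br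
Why: In the Appel reaction bromide displaces the axial oxyphosphonium by SN2 with inversion to give the equatorial (3R) bromide, while the hindered tertiary C8 alcohol should not react.

Step 16
Reactants: 23 (3R,5S,8R,9R,10R,13R)-3-bromo-13-(triethylsilyloxy)labd-14-en-8-ol
Product: 24 (3R,5S,8R,9R,10R,13R)-3-bromolabd-14-ene-8,13-diol
Conditions: Bu4NF, THF, 0 °C to rt
Reagents that add atoms: none
Why: Fluoride cleaves the tertiary triethylsilyl ether and leaves the secondary neopentylic bromide untouched.

Compound list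
1 | (R)-methyl p-tolyl sulfoxide | C[S@@](=O)c1ccc(C)cc1 | starting material
2 | (R)-but-3-yn-1-yl p-tolyl sulfoxide | C#CCC[S@@](=O)c1ccc(C)cc1 | intermediate
3 | methyl 2,2-dimethylpent-4-enoate | C=CCC(C)(C)C(=O)OC | starting material
4 | methyl 2,2-dimethyl-4-oxobutanoate | O=CCC(C)(C)C(=O)OC | intermediate
5 | (E)-6-methoxy-5,5-dimethyl-6-oxohex-3-enoic acid | COC(=O)C(C)(C)/C=C/CC(=O)O | intermediate
6 | methyl (E)-6-chloro-2,2-dimethyl-6-oxohex-3-enoate (acid chloride) | COC(=O)C(C)(C)/C=C/CC(=O)Cl | intermediate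
7 | chloro{4-[(R)-p-tolylsulfinyl]but-1-yn-1-yl}zinc | Cl[Zn]C#CCC[S@@](=O)c1ccc(C)cc1 | intermediate
8 | methyl (E)-2,2-dimethyl-6-oxo-10-[(R)-p-tolylsulfinyl]dec-3-en-7-ynoate | COC(=O)C(C)(C)/C=C/CC(=O)C#CCC[S@@](=O)c1ccc(C)cc1 | intermediate
9 | methyl (3E,7Z)-2,2,8-trimethyl-6-oxo-10-[(R)-p-tolylsulfinyl]deca-3,7-dienoate | COC(=O)C(C)(C)/C=C/CC(=O)/C=C(C)\CC[S@@](=O)c1ccc(C)cc1 | intermediate
10 | potassium trienolate of 9 (C7 deprotonated; C6 and C9 cis on the enolate bond) | [K+].COC(=O)C(C)(C)/C=C/C=C(/[O-])\C=C(C)/CC[S@@](=O)c1ccc(C)cc1 | intermediate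
11 | potassium cyclohexa-1,3-dien-1-olate with ring B closed (C5–H cis to the C1 arm on C10) | [K+].[O-]C1=C[C@](C)(CC[S@@](=O)c2ccc(C)cc2)[C@@H](C(C)(C)C(=O)OC)C=C1 | intermediate
12 | (4aS,8aR)-5,5,8a-trimethyl-7-[(R)-p-tolylsulfinyl]-4a,5,8,8a-tetrahydronaphthalene-2,6(1H,7H)-dione (labdane 5S,10R; trans-fused) | C1[C@]2(C)CC([S@@](=O)c3ccc(C)cc3)C(=O)C(C)(C)[C@H]2C=CC1=O | intermediate
13 | (E)-3-methylpent-2-en-4-yn-1-ol | C#C/C(C)=C/CO | starting material
14 | [(2S,3S)-3-ethynyl-3-methyloxiran-2-yl]methanol | C#C[C@]1(C)O[C@H]1CO | intermediate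
15 | (R)-3-methylpent-4-ene-1,3-diol | C=C[C@](C)(O)CCO | intermediate
16 | (R)-3-methyl-1,3-bis(triethylsilyloxy)pent-4-ene | C=C[C@](C)(O[Si](CC)(CC)CC)CCO[Si](CC)(CC)CC | intermediate
17 | (R)-3-methyl-3-(triethylsilyloxy)pent-4-en-1-ol | C=C[C@](C)(O[Si](CC)(CC)CC)CCO | intermediate
18 | (R)-3-methyl-3-(triethylsilyloxy)pent-4-en-1-yl trifluoromethanesulfonate | C=C[C@](C)(O[Si](CC)(CC)CC)CCOS(=O)(=O)C(F)(F)F | intermediate
19 | (5S,9R,10R,13R)-2-[(R)-p-tolylsulfinyl]-13-(triethylsilyloxy)-17-norlabda-6,14-diene-3,8-dione | C=C[C@](C)(O[Si](CC)(CC)CC)CC[C@@H]1[C@]2(C)CC([S@@](=O)c3ccc(C)cc3)C(=O)C(C)(C)[C@H]2C=CC1=O | intermediate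
20 | (5S,9R,10R,13R)-13-(triethylsilyloxy)-17-norlabda-6,14-diene-3,8-dione | C=C[C@](C)(O[Si](CC)(CC)CC)CC[C@@H]1[C@]2(C)CCC(=O)C(C)(C)[C@H]2C=CC1=O | intermediate
21 | (3S,5S,9R,10R,13R)-3-hydroxy-13-(triethylsilyloxy)-17-norlabd-14-en-8-one (axial 3-OH) | C=C[C@](C)(O[Si](CC)(CC)CC)CC[C@@H]1[C@]2(C)CC[C@H](O)C(C)(C)[C@H]2CCC1=O | intermediate
22 | (3S,5S,8R,9R,10R,13R)-13-(triethylsilyloxy)labd-14-ene-3,8-diol | C=C[C@](C)(O[Si](CC)(CC)CC)CC[C@@H]1[C@]2(C)CC[C@H](O)C(C)(C)[C@H]2CC[C@@]1(C)O | intermediate
23 | (3R,5S,8R,9R,10R,13R)-3-bromo-13-(triethylsilyloxy)labd-14-en-8-ol | C=C[C@](C)(O[Si](CC)(CC)CC)CC[C@@H]1[C@]2(C)CC[C@@H](Br)C(C)(C)[C@H]2CC[C@@]1(C)O | intermediate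
24 | (3R,5S,8R,9R,10R,13R)-3-bromolabd-14-ene-8,13-diol | C=C[C@](C)(O)CC[C@@H]1[C@]2(C)CC[C@@H](Br)C(C)(C)[C@H]2CC[C@@]1(C)O | target

Total step count: 16. Longest linear sequence: 11 steps (3 to 24 through steps 2–6 and 11–16).

Steps most likely to fail

Step 6 (Proposed new method). The trienolate may be protonated at C5 and re-form in the conjugated series, which opens the wrong-sense closure from C1 or C20. Closure at the fully substituted C10 terminus may also be slow enough for sulfoxide elimination or intermolecular Claisen condensation to compete. Finally, the remote sulfinyl group may give no facial bias at C10, so that half of the material is lost on separation.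

Step 15. E2 loss of the axial oxyphosphonium towards C2, Wagner–Meerwein contraction at the neopentylic centre or ionisation of the free tertiary C8 alcohol may outrun the hindered SN2 attack. Fallback: setting out from 22, only the secondary alcohol is sulfonylated (ClCH2SO2Cl, pyridine, 0 °C) to axial chloromethanesulfonate F1, and this discrete sulfonate is displaced with inversion by LiBr in DMF at 50 °C, which comes back to the route at 23.

Step 13. Hydride may add 1,2 to the enone because the β-carbon C6 sits next to the substituted C5, the boron enolate may be protonated early so that the C8 ketone is over-reduced, and a basic work-up may epimerise C9. Fallback: setting out from 20, conjugate reduction with [(Ph3P)CuH]6 and Me3SiCl (THF, −40 °C) traps C8 as trimethylsilyl enol ether F2. LiBH(s-Bu)3 then reduces only the C3 ketone to silyl enol ether alcohol F3, and citric acid in MeOH frees the C8 ketone, which comes back to the route at 21.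

Further compounds
F1 | step 15 | axial 3-chloromethanesulfonate of 22 | C=C[C@](C)(O[Si](CC)(CC)CC)CC[C@@H]1[C@]2(C)CC[C@H](OS(=O)(=O)CCl)C(C)(C)[C@H]2CC[C@@]1(C)O
F2 | step 13 | 8-trimethylsilyl enol ether of 6,7-dihydro-20 | C=C[C@](C)(O[Si](CC)(CC)CC)CC[C@@H]1[C@]2(C)CCC(=O)C(C)(C)[C@H]2CC=C1O[Si](C)(C)C
F3 | step 13 | (3S)-3-hydroxy analogue of F2 | C=C[C@](C)(O[Si](CC)(CC)CC)CC[C@@H]1[C@]2(C)CC[C@H](O)C(C)(C)[C@H]2CC=C1O[Si](C)(C)C
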